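The earlier runs and the new flask come from a simulation on assumed constants; noise was put on by code.

At late times the X readings of both earlier runs climb slowly, from 9 % to 11 % in the south-east run and from 60 % to 63 % in the north-west run, so we freeze that level and ask what it scales with.

| setting | south-east | north-west | theta | eta | gamma | epsilon | beta |
|---|---|---|---|---|---|---|---|
| L | 0.050 M | 0.050 M | 0.050 M | 0.050 M | 0.050 M | 0.050 M | 0.050 M |
| Q | 5 mM | 5 mM | 5.00 mM | 5.00 mM | 5.00 mM | 5.00 mM | 5.00 mM |
| D | 0.0023 mol% | 0.015 mol% | 0.002 mol% | 0.003 mol% | 0.004 mol% | 0.006 mol% | 0.01 mol% |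
| Z | 4 µM | 4 µM | 4.0 µM | 4.0 µM | 4.0 µM | 4.0 µM | 4.0 µM |
| remark | run made earlier | run made earlier |  |  |  |  |  |
| time |  |  | 8.0 min | 8.0 min | 8.0 min | 8.0 min | 8.0 min |

| run | time / min | X / % | L / % |
|---|---|---|---|
| south-east | 0.500 | 9 | 69 |
| south-east | 1.33 | 8 | 51 |
| south-east | 2.50 | 8 | 36 |
| south-east | 4.00 | 9 | 31 |
| south-east | 6.00 | 11 | 21 |
| north-west | 1.00 | 39 | 38 |
| north-west | 2.50 | 52 | 16 |
| north-west | 3.00 | 55 | 15 |
| north-west | 5.00 | 60 | 6 |
| north-west | 6.00 | 63 | 7 |

(readings scatter by 1.5 percentage points)

- a species is counted by the L in it: one E counts as two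
- the analysis behind the earlier runs scatters by 1.5 percentage points, standard deviation
- candidate steps: 2 L -> E; L + D -> X + D; D + Z <-> G; L + Q -> J
- "hardly changes" means that all values lie within two and a half points (for a concentration: within two and a half percent of the largest)

* [X] at the end for theta, eta, gamma, epsilon, beta, in this order
* how the row runs (falls, then rises / rises, then falls / rises all the way / falls all the way / hardly changes)

We build the flask one step at a time. L + D → X + D returns its D, so by itself this step caps [X] at the charge of L, 0.050 M. Now add 2 L → E. In the south-east run L falls from 69 % to 21 % between 0.500 min and 6.00 min, while X goes from 9 % to 11 %. Next add L + Q → J. It uses one L per Q, so J can take at most 10.0 % of the charge, and the south-east readings at 6.00 min then leave about 58.0 % for E.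

Last comes D + Z ⇌ G. The south-east run is charged with 1.15 µM of D, less than its 4 µM of Z, and the north-west run with 7.50 µM, more than its Z. Still, the last readings give 4780 X per D in the south-east run and 4200 in the north-west run. The gap is within what a scatter of 1.5 percentage points on 11 % allows. We therefore freeze their mean, 4490, as the X made per D charged, a turnover number. Our reckoning is then [X] at the end = this number × [D] charged. That gives 0.00449 M, 0.00674 M, 0.00898 M, 0.0135 M and 0.0225 M, rising with D.

The forecast, holding that “Burst and leak scale with D”, gave 0.0052 M, 0.008 M, 0.011 M, 0.0155 M and 0.024 M, rises all the way, and our middle value is lower than its 0.011 M.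

The flasks give 0.00477 M, 0.00636 M, 0.00798 M, 0.0118 M and 0.0233 M, so the row rises all the way.

    2 L → E (k = 0.0860 /M/s)
    L + D → X + D, rate k2*[L]*[D]/(1 + ([L]/Km2) + ([X]/Kp2)) (20.0 mM, 0.300 mM, k = 1.20 × 10⁵ /M/s)
    D + Z ⇌ G (K = 1.20 × 10⁷ /M, k = 60000 /M/s)
    L + Q → J (k = 0.480 /M/s)

In gamma at 8.00 min, G holds 96.1 % of the catalyst and D 3.86 %, and X per D charged comes to 3990, less than our frozen 4490. In beta at 8.00 min, G holds 75.0 % and D 25.0 %, and X per D charged comes to 4660, more than that 4490.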